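**Plan**

Numbering follows the acid chain, C1 (ester carbonyl) to C12 (benzylic CH2); the 1,2-dioxane is O1 (on C6), O2 (on C3), C3, C4, C5, C6.
Retrosynthesis: the C8=C9 alkene is cut first (C8 sulfone 22 + enal 25). The ring carries the unit O2–C3(H)–C2H2–C1O2Me, so O2–C3, C2–C1 and C1–OMe are then cut together, giving the C6 hydroperoxide with a C3=C2 terminal alkene (17), CO and MeOH.
The C6–O1 bond goes back to H2O2 and an oxetane bridging C6 and C8, the oxetane to a 1,3-diol, the diol to the epoxide of a C6=C7 allylic alcohol, and this to an enyne, AlMe3 and acetaldehyde; C4–C5 goes back to an oxazolidinone propionate and propargyl bromide.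
Forward: the open chain C3–C8 is built, the oxetane is closed and reopened, the 1,2-dioxane (the only ring of the target) closes in the key step, and the C9–C12 phenyl piece is joined last.
Stereochemistry: C4 from the Evans auxiliary; the C8 carbinol from CBS reduction, relayed to C6 by hydroxyl-directed epoxidation and inverted once at C6 by H2O2; C3 from the chair of the ring closure (trans to the C4 methyl); 8E from the olefination, 10E from enal 25.

Key step: step 12

Assumption: the C8 carbinol is a spectator centre erased in step 16, so it is carried with defined configuration and left unprotected through the key step; compounds 5 and 6 are volatile and are meant to be carried forward as solutions.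

**Route**

Step 1
Reactants: 1 (4S)-4-benzyl-3-propanoyl-1,3-oxazolidin-2-one; 2 3-bromoprop-1-yne
Product: 3 (4S)-4-benzyl-3-[(2R)-2-methylpent-4-ynoyl]-1,3-oxazolidin-2-one
Conditions: NaN(SiMe3)2, THF, −78 °C; then 2, −78 → −40 °C
Reagents that add atoms: none
Why: Evans asymmetric alkylation, in which the chelated Z sodium enolate is attacked by the propargylic bromide on the face away from the benzyl group, setting C4 as R.

Step 2
Reactants: 3 (4S)-4-benzyl-3-[(2R)-2-methylpent-4-ynoyl]-1,3-oxazolidin-2-one
Product: 4 (2R)-2-methylpent-4-yn-1-ol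
Conditions: LiBH4, H2O (1 equiv), Et2O, 0 °C
Reagents that add atoms: none
Why: Reductive cleavage of the N-acyl oxazolidinone with LiBH4 should free the primary alcohol without touching the alkyne or the stereocentre and return the auxiliary.

Step 3
Reactants: 4 (2R)-2-methylpent-4-yn-1-ol
Product: 5 (2R)-2-methylpent-4-ynal
Conditions: Dess–Martin periodinane, CH2Cl2, 0 °C → rt
Reagents that add atoms: none
Why: Dess–Martin oxidation runs under nearly neutral conditions, so the α-stereocentre of the aldehyde should not epimerise.

Step 4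
Reactants: 5 (2R)-2-methylpent-4-ynal
Product: 6 (3R)-3-methylhex-1-en-5-yne
Conditions: Ph3PCH3Br, KN(SiMe3)2, THF, 0 °C; then 5, −78 → 0 °C
Reagents that add atoms: methyltriphenylphosphonium bromide, C[P+](c1ccccc1)(c1ccccc1)c1ccccc1.[Br-]
Why: Wittig methylenation with the ylide at low temperature should turn the aldehyde into the C3 vinyl group faster than the α-centre can enolise.

Step 5
Reactants: 6 (3R)-3-methylhex-1-en-5-yne; 7 acetaldehyde
Product: 9 (3E,6R)-4,6-dimethylocta-3,7-dien-2-ol (both C2 epimers), via alkenyldimethylalane 8 (not isolated)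
Conditions: Al(CH3)3, (C5H5)2ZrCl2 (0.25 equiv), CH2Cl2, 0 °C → rt; then 7, −78 → 0 °C; aq. potassium sodium tartrate
Reagents that add atoms: trimethylaluminium, C[Al](C)C
Why: Zirconium-catalysed Negishi carboalumination adds methyl and aluminium syn across the terminal alkyne (methyl to the internal carbon) much faster than it touches the monosubstituted alkene, and the alkenylalane should add to acetaldehyde with retention of the E geometry; the new carbinol centre (target C8) is uncontrolled and is erased in step 6.

Step 6
Reactants: 9 (3E,6R)-4,6-dimethylocta-3,7-dien-2-ol (both C2 epimers)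
Product: 10 (3E,6R)-4,6-dimethylocta-3,7-dien-2-one
Conditions: MnO2, CH2Cl2, rt
Reagents that add atoms: none
Why: MnO2 oxidation is selective for the allylic alcohol and converges both C2 epimers on one enone.

Step 7
Reactants: 10 (3E,6R)-4,6-dimethylocta-3,7-dien-2-one
Product: 11 (2R,3E,6R)-4,6-dimethylocta-3,7-dien-2-ol
Conditions: (S)-2-methyl-CBS-oxazaborolidine (0.2 equiv), catecholborane, toluene, −78 °C
Reagents that add atoms: none
Why: Corey–Bakshi–Shibata reduction, in which the alkenyl group acts as the large substituent so that the S catalyst should give the 2R alcohol (target C8), while catecholborane at −78 °C reduces 1,2 without hydroborating the terminal alkene.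

Step 8
Reactants: 11 (2R,3E,6R)-4,6-dimethylocta-3,7-dien-2-ol
Product: 12 (1R)-1-[(2S,3S)-3-methyl-3-[(2R)-2-methylbut-3-en-1-yl]oxiran-2-yl]ethan-1-ol
Conditions: mCPBA, CH2Cl2, 0 °C
Reagents that add atoms: 3-chloroperoxybenzoic acid (mCPBA), OOC(=O)c1cccc(Cl)c1
Why: Hydroxyl-directed peracid epoxidation, in which allylic 1,3-strain with the cis methyl group holds the carbinol hydrogen in the alkene plane so that the hydrogen-bonded peracid attacks the face bearing the hydroxyl and gives the threo epoxy alcohol (oxirane 2S,3S), the less nucleophilic monosubstituted alkene reacting far more slowly.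

Step 9
Reactants: 12 (1R)-1-[(2S,3S)-3-methyl-3-[(2R)-2-methylbut-3-en-1-yl]oxiran-2-yl]ethan-1-ol
Product: 13 (2R,4S,6R)-4,6-dimethyloct-7-ene-2,4-diol
Conditions: NaAlH2(OCH2CH2OCH3)2, THF, 0 °C → rt
Reagents that add atoms: none
Why: Hydroxyl-directed reductive opening of a 2,3-epoxy alcohol, in which the aluminate formed at the carbinol delivers hydride to the adjacent epoxide carbon, giving the 1,3-diol and leaving the tertiary C–O bond (target C6) untouched.

Step 10
Reactants: 13 (2R,4S,6R)-4,6-dimethyloct-7-ene-2,4-diol
Product: 15 (2S,4S)-2,4-dimethyl-2-[(2R)-2-methylbut-3-en-1-yl]oxetane, via secondary tosylate 14 (not isolated)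
Conditions: n-BuLi (1 equiv), THF, 0 °C; TsCl (1 equiv); then n-BuLi (1 equiv), 0 → 45 °C
Reagents that add atoms: none
Why: Williamson-type oxetane synthesis from a 1,3-diol, in which only the secondary alkoxide is sulfonylated and the tertiary alkoxide then displaces the tosylate in a 4-exo-tet closure, with inversion at the carbinol carbon and retention at the tertiary centre.

Step 11
Reactants: 15 (2S,4S)-2,4-dimethyl-2-[(2R)-2-methylbut-3-en-1-yl]oxetane; 16 hydrogen peroxide
Product: 17 (2S,4R,6R)-4-hydroperoxy-4,6-dimethyloct-7-en-2-ol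
Conditions: anhydrous H2O2 in Et2O (excess), Me3SiOSO2CF3 (cat.), −78 → 0 °C
Reagents that add atoms: none
Why: Lewis-acid-mediated perhydrolysis of a tertiary oxetane, in which H2O2 attacks the activated ring at the more substituted carbon with inversion, setting C6 as R and releasing the secondary alcohol.

Step 12
Reactants: 17 (2S,4R,6R)-4-hydroperoxy-4,6-dimethyloct-7-en-2-ol; 18 carbon monoxide; 19 methanol
Product: 20 methyl 2-[(3S,4R,6R)-6-[(2S)-2-hydroxypropyl]-4,6-dimethyl-1,2-dioxan-3-yl]acetate
Conditions: Pd(O2CCF3)2 (10 mol%), 1,4-benzoquinone (2 equiv), CO (1 atm), MeOH–CH2Cl2, 0 °C → rt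
Reagents that add atoms: none
Why: Proposed new method: divalent palladium activates the terminal alkene of 17 and the tertiary hydroperoxide oxygen adds to the internal carbon (6-exo-trig), closing the 1,2-dioxane and leaving a primary alkyl–palladium that should take up CO faster than it loses the hydrogen on C3, after which methanolysis of the acyl–palladium releases the ester and zerovalent palladium, which benzoquinone returns to the divalent state. The closest known reactions are the divalent-palladium-catalysed Wacker-type cyclisation of unsaturated tertiary hydroperoxides to 3-alkenyl-1,2-dioxanes with benzoquinone as oxidant and the palladium-catalysed intramolecular alkoxycarbonylation of hydroxy alkenes to tetrahydropyranyl acetates; the proposal joins the nucleophile of the first to the carbonylative ending of the second. The ring should close through a chair in which the C4 methyl and the C6 hydroxypropyl arm are equatorial (fixed by their preset cis relation, the C6 methyl being axial) and the palladium-bound alkene is equatorial too, which sets C3 as S, trans to the C4 methyl. The step needs CO insertion to outrun β-hydride elimination (CO atmosphere, unhindered primary alkyl–palladium), the hydroperoxide to outcompete the free secondary hydroxyl (which could reach the alkene only through a seven-membered ring) and the O–O bond to survive; the hydroperoxide is tertiary and cannot fragment to a carbonyl, there is no second alkene, and a quinone in place of a copper salt as reoxidant avoids one-electron cleavage of the peroxide.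

Step 13
Reactants: 20 methyl 2-[(3S,4R,6R)-6-[(2S)-2-hydroxypropyl]-4,6-dimethyl-1,2-dioxan-3-yl]acetate
Product: 21 methyl 2-[(3S,4R,6R)-4,6-dimethyl-6-[(2R)-2-[(1-phenyl-1H-tetrazol-5-yl)sulfanyl]propyl]-1,2-dioxan-3-yl]acetate
Conditions: 1-phenyl-1H-tetrazole-5-thiol, PPh3, diisopropyl azodicarboxylate, THF, 0 °C
Reagents that add atoms: 1-phenyl-1H-tetrazole-5-thiol, Sc1nnnn1-c1ccccc1
Why: Mitsunobu thioetherification, in which the acidic tetrazolethiol displaces the activated secondary carbinol with inversion, the ester and the hindered dialkyl peroxide being expected to stay inert to PPh3 at 0 °C.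

Step 14
Reactants: 21 methyl 2-[(3S,4R,6R)-4,6-dimethyl-6-[(2R)-2-[(1-phenyl-1H-tetrazol-5-yl)sulfanyl]propyl]-1,2-dioxan-3-yl]acetate
Product: 22 methyl 2-[(3S,4R,6R)-4,6-dimethyl-6-[(2R)-2-[(1-phenyl-1H-tetrazol-5-yl)sulfonyl]propyl]-1,2-dioxan-3-yl]acetate
Conditions: (NH4)6Mo7O24·4H2O (cat.), 30% aq. H2O2, EtOH, 0 °C → rt
Reagents that add atoms: hydrogen peroxide (compound 16), OO
Why: Molybdate-catalysed H2O2 oxidation of the sulfide to the sulfone should leave a dialkyl peroxide and a methyl ester unchanged.

Step 15
Reactants: 23 prop-2-en-1-ylbenzene (allylbenzene); 24 (E)-but-2-enal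
Product: 25 (E)-4-phenylbut-2-enal
Conditions: second-generation Hoveyda–Grubbs catalyst (2 mol%), CH2Cl2, 40 °C
Reagents that add atoms: none
Why: Olefin cross-metathesis between a terminal alkene and an electron-poor enal is selective for the cross product and should give the thermodynamically favoured E enal.

Step 16
Reactants: 22 methyl 2-[(3S,4R,6R)-4,6-dimethyl-6-[(2R)-2-[(1-phenyl-1H-tetrazol-5-yl)sulfonyl]propyl]-1,2-dioxan-3-yl]acetate; 25 (E)-4-phenylbut-2-enal
Product: 26 methyl 2-[(3S,4R,6R)-4,6-dimethyl-6-[(2E,4E)-2-methyl-6-phenylhexa-2,4-dien-1-yl]-1,2-dioxan-3-yl]acetate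
Conditions: KN(SiMe3)2, DME, −60 °C; then 25; → rt
Reagents that add atoms: none
Why: Julia–Kocienski olefination, in which the sulfonyl carbanion (the most acidic C–H, formed at low temperature) adds to the enal and Smiles rearrangement with loss of SO2 and the tetrazololate forms the C8=C9 bond, E being expected to be favoured with a conjugated aldehyde because the adducts can equilibrate before the rearrangement, while the 10E bond comes unchanged from 25.

**Compound list**

1 | (4S)-4-benzyl-3-propanoyl-1,3-oxazolidin-2-one | O=C1OC[C@H](Cc2ccccc2)N1C(=O)CC | starting material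
2 | 3-bromoprop-1-yne (propargyl bromide) | C#CCBr | starting material
3 | (4S)-4-benzyl-3-[(2R)-2-methylpent-4-ynoyl]-1,3-oxazolidin-2-one | O=C1OC[C@H](Cc2ccccc2)N1C(=O)[C@H](C)CC#C | intermediate
4 | (2R)-2-methylpent-4-yn-1-ol | OC[C@H](C)CC#C | intermediate
5 | (2R)-2-methylpent-4-ynal | O=C[C@H](C)CC#C | intermediate
6 | (3R)-3-methylhex-1-en-5-yne | C=C[C@H](C)CC#C | intermediate
7 | acetaldehyde | CC=O | starting material
8 | dimethyl[(1E,4R)-2,4-dimethylhexa-1,5-dien-1-yl]alumane | C=C[C@H](C)C/C(C)=C/[Al](C)C | intermediate
9 | (3E,6R)-4,6-dimethylocta-3,7-dien-2-ol (both C2 epimers) | C=C[C@H](C)C/C(C)=C/C(C)O | intermediate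
10 | (3E,6R)-4,6-dimethylocta-3,7-dien-2-one | C=C[C@H](C)C/C(C)=C/C(C)=O | intermediate
11 | (2R,3E,6R)-4,6-dimethylocta-3,7-dien-2-ol | C=C[C@H](C)C/C(C)=C/[C@@H](C)O | intermediate
12 | (1R)-1-[(2S,3S)-3-methyl-3-[(2R)-2-methylbut-3-en-1-yl]oxiran-2-yl]ethan-1-ol | C=C[C@H](C)C[C@]1(C)O[C@H]1[C@@H](C)O | intermediate
13 | (2R,4S,6R)-4,6-dimethyloct-7-ene-2,4-diol | C=C[C@H](C)C[C@](C)(O)C[C@@H](C)O | intermediate
14 | (2R,4S,6R)-4-hydroxy-4,6-dimethyloct-7-en-2-yl 4-methylbenzenesulfonate | C=C[C@H](C)C[C@](C)(O)C[C@@H](C)OS(=O)(=O)c1ccc(C)cc1 | intermediate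
15 | (2S,4S)-2,4-dimethyl-2-[(2R)-2-methylbut-3-en-1-yl]oxetane | C=C[C@H](C)C[C@@]1(C)C[C@H](C)O1 | intermediate
16 | hydrogen peroxide | OO | starting material
17 | (2S,4R,6R)-4-hydroperoxy-4,6-dimethyloct-7-en-2-ol | C=C[C@H](C)C[C@](C)(C[C@H](C)O)OO | intermediate
18 | carbon monoxide | [C-]#[O+] | starting material
19 | methanol | CO | starting material
20 | methyl 2-[(3S,4R,6R)-6-[(2S)-2-hydroxypropyl]-4,6-dimethyl-1,2-dioxan-3-yl]acetate | COC(=O)C[C@@H]1OO[C@@](C)(C[C@H](C)O)C[C@H]1C | intermediate
21 | methyl 2-[(3S,4R,6R)-4,6-dimethyl-6-[(2R)-2-[(1-phenyl-1H-tetrazol-5-yl)sulfanyl]propyl]-1,2-dioxan-3-yl]acetate | COC(=O)C[C@@H]1OO[C@@](C)(C[C@@H](C)Sc2nnnn2-c2ccccc2)C[C@H]1C | intermediate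
22 | methyl 2-[(3S,4R,6R)-4,6-dimethyl-6-[(2R)-2-[(1-phenyl-1H-tetrazol-5-yl)sulfonyl]propyl]-1,2-dioxan-3-yl]acetate | COC(=O)C[C@@H]1OO[C@@](C)(C[C@@H](C)S(=O)(=O)c2nnnn2-c2ccccc2)C[C@H]1C | intermediate
23 | prop-2-en-1-ylbenzene (allylbenzene) | C=CCc1ccccc1 | starting material
24 | (E)-but-2-enal | C/C=C/C=O | starting material
25 | (E)-4-phenylbut-2-enal | O=C/C=C/Cc1ccccc1 | intermediate
26 | methyl 2-[(3S,4R,6R)-4,6-dimethyl-6-[(2E,4E)-2-methyl-6-phenylhexa-2,4-dien-1-yl]-1,2-dioxan-3-yl]acetate | COC(=O)C[C@@H]1OO[C@@](C)(C/C(C)=C/C=C/Cc2ccccc2)C[C@H]1C | target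

**Step count and risks**

Total: 16 steps. Longest linear sequence: 15 steps (steps 1–14 and 16); step 15 makes the side-chain enal.

Step 12 (key step, proposed new method). The hydroperoxide may be reduced by CO or by zerovalent palladium before it cyclises, β-hydride elimination may win over CO insertion, or closure through a chair with an axial alkene may erode the C3 selectivity. The fallback uses known chemistry, sets out from oxetane 15 and comes back at 20. Cross-metathesis of 15 with methyl acrylate (second-generation Hoveyda–Grubbs catalyst, CH2Cl2, 40 °C) should give methyl (2E,4R)-5-[(2S,4S)-2,4-dimethyloxetan-2-yl]-4-methylpent-2-enoate F1. Opening of its oxetane with H2O2 and Me3SiOSO2CF3 as in step 11 should give methyl (2E,4R,6R,8S)-6-hydroperoxy-8-hydroxy-4,6-dimethylnon-2-enoate F2. Amine-catalysed intramolecular conjugate addition of the hydroperoxide to the enoate (Et2NH, CF3CH2OH, rt), a reversible 6-exo closure that should settle on the all-equatorial 3,4-trans ring, then gives 20.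

Step 16. The sulfonyl carbanion may abstract a proton from the doubly activated C4 methylene of enal 25 instead of adding to it. The base may also deprotonate next to the ester, which would be followed by β-elimination of the peroxide and ring opening. Selectivity for E at the trisubstituted alkene may be incomplete. The fallback sets out from sulfone 22 and comes back at 26. Olefination of 22 with the non-enolisable (E)-3-(tributylstannyl)prop-2-enal, with KN(SiMe3)2 added to the mixture of both partners so that the carbanion is trapped as it forms, should give methyl 2-[(3S,4R,6R)-4,6-dimethyl-6-[(2E,4E)-2-methyl-5-(tributylstannyl)penta-2,4-dien-1-yl]-1,2-dioxan-3-yl]acetate F3. Stille coupling of F3 with benzyl bromide (tris(dibenzylideneacetone)dipalladium, Pd2(dba)3, with P(2-furyl)3, THF, 50 °C) then attaches the benzyl group under neutral conditions and gives 26. This fallback removes the proton-transfer problem but not the question of E selectivity.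

Step 11. The activated oxetane may ionise at the tertiary carbon, which would erode the inversion at C6 or let the alkene capture the cation, or H2O2 may attack the secondary carbon. The fallback gives up the stereospecific opening, sets out from enone 10 and comes back at 17. Reduction of 10 with the R enantiomer of the CBS catalyst and catecholborane should give (2S,3E,6R)-4,6-dimethylocta-3,7-dien-2-ol F4. Cobalt-catalysed Mukaiyama–Isayama hydroperoxysilylation of its trisubstituted alkene (bis(2,2,6,6-tetramethylheptane-3,5-dionato)cobalt, Co(thd)2, O2, Et3SiH, ClCH2CH2Cl, rt, stopped before the monosubstituted alkene reacts) should give (2S,6R)-4,6-dimethyl-4-[(triethylsilyl)peroxy]oct-7-en-2-ol F5 as both C4 epimers, since the radical step is not stereocontrolled. Cleavage of the silyl peroxide (K2CO3, MeOH, 0 °C) then gives 17 together with its epimer (2S,4S,6R)-4-hydroperoxy-4,6-dimethyloct-7-en-2-ol F6, to be separated by chromatography here or after the key step.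

**Further compounds**

F1 | step 12 | methyl (2E,4R)-5-[(2S,4S)-2,4-dimethyloxetan-2-yl]-4-methylpent-2-enoate | COC(=O)/C=C/[C@H](C)C[C@@]1(C)C[C@H](C)O1
F2 | step 12 | methyl (2E,4R,6R,8S)-6-hydroperoxy-8-hydroxy-4,6-dimethylnon-2-enoate | COC(=O)/C=C/[C@H](C)C[C@](C)(C[C@H](C)O)OO
F3 | step 16 | methyl 2-[(3S,4R,6R)-4,6-dimethyl-6-[(2E,4E)-2-methyl-5-(tributylstannyl)penta-2,4-dien-1-yl]-1,2-dioxan-3-yl]acetate | COC(=O)C[C@@H]1OO[C@@](C)(C/C(C)=C/C=C/[Sn](CCCC)(CCCC)CCCC)C[C@H]1C
F4 | step 11 | (2S,3E,6R)-4,6-dimethylocta-3,7-dien-2-ol | C=C[C@H](C)C/C(C)=C/[C@H](C)O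
F5 | step 11 | (2S,6R)-4,6-dimethyl-4-[(triethylsilyl)peroxy]oct-7-en-2-ol (both C4 epimers) | C=C[C@H](C)CC(C)(C[C@H](C)O)OO[Si](CC)(CC)CC
F6 | step 11 | (2S,4S,6R)-4-hydroperoxy-4,6-dimethyloct-7-en-2-ol | C=C[C@H](C)C[C@@](C)(C[C@H](C)O)OO
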